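**Retrosynthetic overview** (atoms numbered from the lactone carbonyl, C1, to the CH2 on C3 of the furan, C15)

1. The plan rests on the (E)-trisubstituted C12=C13 olefin, which carries CH3 on C12 and the C14–C15–furan arm on C13 and is skipped to C8=C9 across C10–C11. It is cut at C12–CH3 and C13–C14 into a terminal C12≡C13 alkyne, a methyl group from Me3Al and 2-(furan-3-yl)ethylzinc iodide, joined in one flask.
2. After that step: the two acetates go back to the 5,10-diol, and the γ-lactone ring (O–C1–C2–C3–C4) to diethyl malonate (C1, C2) and a (4S,5R) epoxy alcohol. The epoxy alcohol goes back to the C5 aldehyde and isopropenylmagnesium bromide (C3, C4, 4-CH3), with a Sharpless epoxidation setting C4 and C5.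
3. Before it: the enynol comes from an (E)-enal by catalytic asymmetric propargylation (sets C10), and the enal from pent-4-yn-1-ol by methylalumination and trapping with formaldehyde (C8=C9).
4. Ring order: the furan ring arrives intact in the zinc reagent (step 7); the γ-lactone ring is the only ring closed (step 13).

Key step: step 7

Remark: in step 4 the (S)-acid is taken to send the allenylboronate to the Si face of the enal (the (R)-acid being associated with Re-face attack on aldehydes); were the sense the opposite, the antipodal acid would be used.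

**Route**

Step 1
Reactants: 1 pent-4-yn-1-ol
Product: 2 tert-butyl(dimethyl)(pent-4-yn-1-yloxy)silane
Conditions: TBSCl, imidazole, CH2Cl2, 0 °C to rt
Reagents that add atoms: tert-butyldimethylsilyl chloride (TBSCl), CC(C)(C)[Si](C)(C)Cl
Why: Silylation of a primary alcohol with TBSCl and imidazole is routine, and the TBS ether is inert to the organoaluminium, organozinc and palladium chemistry ahead.

Step 2
Reactants: 2 tert-butyl(dimethyl)(pent-4-yn-1-yloxy)silane, 3 trimethylaluminium, 4 paraformaldehyde (source of formaldehyde)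
Product: 7 (2E)-6-[(tert-butyldimethylsilyl)oxy]-3-methylhex-2-en-1-ol, via alkenyldimethylalane 5 (not isolated), via lithium alkenylalanate 6 (not isolated)
Conditions: 3 (2 equiv), Cp2ZrCl2 (0.25 equiv), CH2Cl2, 0 °C to rt; volatiles removed; n-BuLi, THF/hexane, −78 to 0 °C; 4, 0 °C to rt; aq. potassium sodium tartrate
Reagents that add atoms: none
Why: Negishi zirconium-catalysed methylalumination adds CH3 and aluminium syn across the terminal alkyne with CH3 on the internal carbon, and the alanate formed with n-BuLi adds to formaldehyde with retention at the alkenyl carbon, so the (E)-trisubstituted C8=C9 allylic alcohol should result.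

Step 3
Reactants: 7 (2E)-6-[(tert-butyldimethylsilyl)oxy]-3-methylhex-2-en-1-ol
Product: 8 (2E)-6-[(tert-butyldimethylsilyl)oxy]-3-methylhex-2-enal
Conditions: MnO2 (excess), CH2Cl2, rt
Reagents that add atoms: none
Why: MnO2 oxidises the allylic alcohol selectively to the enal under neutral conditions that leave the silyl ether and the (E)-geometry untouched.

Step 4
Reactants: 8 (2E)-6-[(tert-butyldimethylsilyl)oxy]-3-methylhex-2-enal, 9 allenylboronic acid pinacol ester
Product: 11 (4S,5E)-9-[(tert-butyldimethylsilyl)oxy]-6-methylnon-5-en-1-yn-4-ol, via O-pinacolboryl ether 10 (not isolated)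
Conditions: (S)-3,3'-bis(2,4,6-triisopropylphenyl)-1,1'-binaphthyl-2,2'-diyl hydrogen phosphate (5 mol%), 4 Å MS, toluene, 0 °C; aq. NaHCO3 work-up
Reagents that add atoms: none
Why: Chiral-phosphoric-acid-catalysed propargylation with an allenylboronate runs through a closed six-membered SE2' transition state in which the acid binds the boronate oxygen and the formyl hydrogen, so the homopropargylic alcohol (no allenyl isomer) is formed and the catalyst antipode sets C10 as (S) by Si-face attack.

Step 5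
Reactants: 12 2-(furan-3-yl)ethanol
Product: 13 3-(2-iodoethyl)furan
Conditions: I2, PPh3, imidazole, CH2Cl2, 0 °C to rt, dark
Reagents that add atoms: iodine, II
Why: The PPh3/I2/imidazole (Appel-type) iodination converts the primary alcohol into the iodide by SN2 displacement of an alkoxyphosphonium ion under nearly neutral conditions that the furan tolerates.

Step 6
Reactants: 13 3-(2-iodoethyl)furan
Product: 14 2-(furan-3-yl)ethylzinc iodide (titrated THF solution, used directly)
Conditions: Zn dust (activated with 1,2-dibromoethane and TMSCl), LiCl, THF, 40 °C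
Reagents that add atoms: zinc, [Zn]
Why: Direct insertion of activated zinc into a primary alkyl iodide, accelerated by LiCl, is a standard preparation of alkylzinc iodides and leaves the furan untouched.

Step 7
Reactants: 11 (4S,5E)-9-[(tert-butyldimethylsilyl)oxy]-6-methylnon-5-en-1-yn-4-ol, 3 trimethylaluminium, 14 2-(furan-3-yl)ethylzinc iodide
Product: 17 (4E,6S,8E)-1-[(tert-butyldimethylsilyl)oxy]-11-(furan-3-yl)-4,8-dimethylundeca-4,8-dien-6-ol, via alkenylalane aluminium alkoxide 15 (not isolated), via alkenyl iodide aluminium alkoxide 16 (not isolated)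
Conditions: 3 (3 equiv), Cp2ZrCl2 (0.3 equiv), CH2Cl2, 0 °C to rt; I2 (1.1 equiv), THF, −30 to 0 °C; MeOH, −30 °C (quench of residual Al–CH3); 14 (3 equiv), Pd(PPh3)4 (5 mol%), THF/DMF, rt to 40 °C; aq. potassium sodium tartrate
Reagents that add atoms: none
Why: Me3Al first turns the C10 hydroxyl into its dimethylaluminium alkoxide, and the methylzirconium species formed from Cp2ZrCl2 and Me3Al then adds CH3 and metal syn across the terminal alkyne with CH3 on the internal carbon C12, so that after zirconium-to-aluminium exchange the (E)-alkenylalane 15 carries aluminium on C13 cis to the new methyl. Iodinolysis of the alkenyl C–Al bond proceeds with retention to give 16, residual Al–CH3 bonds are destroyed with methanol so that methyl transfer cannot compete, and oxidative addition of the C–I bond to zerovalent palladium, transmetalation of the furylethyl group from zinc to the divalent alkenylpalladium iodide and reductive elimination, all with retention, form C13–C14. The closest known reaction type is the Negishi sequence of zirconium-catalysed methylalumination, iodination and Pd(PPh3)4-catalysed coupling of homoallyl- or homobenzyl-type alkylzinc halides with (E)-alkenyl iodides, a standard entry to 1,5-diene terpenoid chains, and free homopropargylic alcohols are usual substrates as their aluminium alkoxides. No ring is closed and no stereocentre is created; C10 is untouched because its C–O bond is never activated. The selectivities needed are regiochemistry (CH3 on C12, not C13), syn addition, and retention through iodination and coupling, which together place C11 and C14 trans; the first two are intrinsic to the four-centre carbometalation of a terminal alkyne, the last to the stereospecific elementary steps at aluminium and palladium. The TBS ether and the C8=C9 olefin are inert, and the furan enters only after the iodine has been consumed.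

Step 8
Reactants: 17 (4E,6S,8E)-1-[(tert-butyldimethylsilyl)oxy]-11-(furan-3-yl)-4,8-dimethylundeca-4,8-dien-6-ol
Product: 18 (4E,6S,8E)-1-[(tert-butyldimethylsilyl)oxy]-6-[(tert-butyldiphenylsilyl)oxy]-11-(furan-3-yl)-4,8-dimethylundeca-4,8-diene
Conditions: TBDPSCl, imidazole, DMAP (cat.), DMF, rt
Reagents that add atoms: tert-butyldiphenylsilyl chloride (TBDPSCl), CC(C)(C)[Si](Cl)(c1ccccc1)c1ccccc1
Why: Imidazole/DMAP-promoted silylation of the secondary allylic alcohol installs a TBDPS ether that will outlast the selective removal of the primary TBS group and the basic, oxidative and thermal steps up to step 14.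

Step 9
Reactants: 18 (4E,6S,8E)-1-[(tert-butyldimethylsilyl)oxy]-6-[(tert-butyldiphenylsilyl)oxy]-11-(furan-3-yl)-4,8-dimethylundeca-4,8-diene
Product: 19 (4E,6S,8E)-6-[(tert-butyldiphenylsilyl)oxy]-11-(furan-3-yl)-4,8-dimethylundeca-4,8-dien-1-ol
Conditions: PPTS (cat.), MeOH, rt
Reagents that add atoms: none
Why: Mild acid-catalysed methanolysis cleaves the unhindered primary TBS ether far faster than the hindered secondary TBDPS ether, and PPTS is too weak an acid to harm the furan or ionise the allylic silyl ether.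

Step 10
Reactants: 19 (4E,6S,8E)-6-[(tert-butyldiphenylsilyl)oxy]-11-(furan-3-yl)-4,8-dimethylundeca-4,8-dien-1-ol
Product: 20 (4E,6S,8E)-6-[(tert-butyldiphenylsilyl)oxy]-11-(furan-3-yl)-4,8-dimethylundeca-4,8-dienal
Conditions: Dess–Martin periodinane, NaHCO3, CH2Cl2, 0 °C to rt
Reagents that add atoms: none
Why: Buffered Dess–Martin oxidation takes the primary alcohol to the aldehyde without over-oxidation and does not touch the olefins, the furan or the silyl ether.

Step 11
Reactants: 20 (4E,6S,8E)-6-[(tert-butyldiphenylsilyl)oxy]-11-(furan-3-yl)-4,8-dimethylundeca-4,8-dienal, 21 isopropenylmagnesium bromide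
Product: 22 (3RS,6E,8S,10E)-8-[(tert-butyldiphenylsilyl)oxy]-13-(furan-3-yl)-2,6,10-trimethyltrideca-1,6,10-trien-3-ol (both epimers at the carbinol carbon, which is C5 of the target)
Conditions: 21, THF, −78 °C; sat. aq. NH4Cl
Reagents that add atoms: none
Why: Addition of the alkenyl Grignard reagent to the aldehyde is fast at −78 °C and gives the 2-methylallylic alcohol; the remote C10 centre exerts no facial control, so both C5 epimers are expected and are dealt with in step 12.

Step 12
Reactants: 22 (3RS,6E,8S,10E)-8-[(tert-butyldiphenylsilyl)oxy]-13-(furan-3-yl)-2,6,10-trimethyltrideca-1,6,10-trien-3-ol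
Product: 23 (1R,4E,6S,8E)-6-[(tert-butyldiphenylsilyl)oxy]-11-(furan-3-yl)-4,8-dimethyl-1-[(2S)-2-methyloxiran-2-yl]undeca-4,8-dien-1-ol
Conditions: Ti(OiPr)4 (15 mol%), D-(−)-diisopropyl tartrate (20 mol%), TBHP (0.6 equiv), 4 Å MS, CH2Cl2, −20 °C
Reagents that add atoms: tert-butyl hydroperoxide (TBHP), CC(C)(C)OO
Why: Under Sharpless asymmetric epoxidation (kinetic resolution) conditions with D-(−)-tartrate the (5R) secondary allylic alcohol reacts much faster than its (5S) epimer and is epoxidised from the face that gives the erythro epoxy alcohol, which sets C4 as (S) by reagent control, only the olefin next to the free hydroxyl being oxidised because titanium delivers the peroxide within the alkoxide complex; the unreacted (5S)-epimer is separated and can be recycled by oxidation and reduction.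

Step 13
Reactants: 23 (1R,4E,6S,8E)-6-[(tert-butyldiphenylsilyl)oxy]-11-(furan-3-yl)-4,8-dimethyl-1-[(2S)-2-methyloxiran-2-yl]undeca-4,8-dien-1-ol, 24 diethyl malonate
Product: 26 ethyl (3RS,5S)-5-[(1R,4E,6S,8E)-6-[(tert-butyldiphenylsilyl)oxy]-11-(furan-3-yl)-1-hydroxy-4,8-dimethylundeca-4,8-dien-1-yl]-5-methyl-2-oxooxolane-3-carboxylate, via open-chain dihydroxy malonate 25 (not isolated)
Conditions: 24 (3 equiv), NaOEt (2.5 equiv), EtOH, 70 °C; AcOH quench
Reagents that add atoms: none
Why: The malonate anion opens the 2,2-disubstituted epoxide by SN2 attack at its CH2 terminus (C3) without touching the C4–O bond, and the tertiary alkoxide so freed closes the five-membered lactone onto one ester group (the classical malonate synthesis of γ-lactones), so C4 and C5 keep their configuration while any Payne-type epoxide migration stays reversible and drains through the more reactive terminal epoxide.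

Step 14
Reactants: 26 ethyl (3RS,5S)-5-[(1R,4E,6S,8E)-6-[(tert-butyldiphenylsilyl)oxy]-11-(furan-3-yl)-1-hydroxy-4,8-dimethylundeca-4,8-dien-1-yl]-5-methyl-2-oxooxolane-3-carboxylate
Product: 27 (5S)-5-[(1R,4E,6S,8E)-6-[(tert-butyldiphenylsilyl)oxy]-11-(furan-3-yl)-1-hydroxy-4,8-dimethylundeca-4,8-dien-1-yl]-5-methyloxolan-2-one
Conditions: LiCl, H2O, DMSO, 140 °C
Reagents that add atoms: none
Why: Krapcho dealkoxycarbonylation in wet DMSO with LiCl hydrolyses the activated malonate-type ester and the acid loses CO2, under neutral conditions that spare the lactone, the silyl ether, the olefins and the furan.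

Step 15
Reactants: 27 (5S)-5-[(1R,4E,6S,8E)-6-[(tert-butyldiphenylsilyl)oxy]-11-(furan-3-yl)-1-hydroxy-4,8-dimethylundeca-4,8-dien-1-yl]-5-methyloxolan-2-one
Product: 28 (5S)-5-[(1R,4E,6S,8E)-11-(furan-3-yl)-1,6-dihydroxy-4,8-dimethylundeca-4,8-dien-1-yl]-5-methyloxolan-2-one
Conditions: TBAF, AcOH, THF, 0 °C to rt
Reagents that add atoms: none
Why: Fluoride cleaves the Si–O bond of the TBDPS ether, and buffering with acetic acid keeps the medium from opening the lactone or shifting it to the C5 oxygen.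

Step 16
Reactants: 28 (5S)-5-[(1R,4E,6S,8E)-11-(furan-3-yl)-1,6-dihydroxy-4,8-dimethylundeca-4,8-dien-1-yl]-5-methyloxolan-2-one
Product: 29 irciformonin F, (1R,4E,6S,8E)-11-(furan-3-yl)-4,8-dimethyl-1-[(2S)-2-methyl-5-oxooxolan-2-yl]undeca-4,8-diene-1,6-diyl diacetate
Conditions: Ac2O, pyridine, DMAP (cat.), CH2Cl2, 0 °C to rt
Reagents that add atoms: acetic anhydride, CC(=O)OC(C)=O
Why: DMAP-catalysed acetylation with acetic anhydride esterifies both secondary hydroxyls (C5 and C10) in one operation without affecting any stereocentre, which completes the target.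

**Compound list**

1 | pent-4-yn-1-ol | OCCCC#C | starting material
2 | tert-butyl(dimethyl)(pent-4-yn-1-yloxy)silane | C#CCCCO[Si](C)(C)C(C)(C)C | intermediate
3 | trimethylaluminium | C[Al](C)C | starting material
4 | paraformaldehyde (written as formaldehyde) | C=O | starting material
5 | {(1E)-5-[(tert-butyldimethylsilyl)oxy]-2-methylpent-1-en-1-yl}dimethylalumane | C[Al](C)/C=C(\C)CCCO[Si](C)(C)C(C)(C)C | intermediate
6 | lithium butyl{(1E)-5-[(tert-butyldimethylsilyl)oxy]-2-methylpent-1-en-1-yl}dimethylalanuide | [Li+].CCCC[Al-](C)(C)/C=C(\C)CCCO[Si](C)(C)C(C)(C)C | intermediate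
7 | (2E)-6-[(tert-butyldimethylsilyl)oxy]-3-methylhex-2-en-1-ol | OC/C=C(\C)CCCO[Si](C)(C)C(C)(C)C | intermediate
8 | (2E)-6-[(tert-butyldimethylsilyl)oxy]-3-methylhex-2-enal | O=C/C=C(\C)CCCO[Si](C)(C)C(C)(C)C | intermediate
9 | allenylboronic acid pinacol ester | C=C=CB1OC(C)(C)C(C)(C)O1 | starting material
10 | 2-{[(4S,5E)-9-[(tert-butyldimethylsilyl)oxy]-6-methylnon-5-en-1-yn-4-yl]oxy}-4,4,5,5-tetramethyl-1,3,2-dioxaborolane | C#CC[C@H](OB1OC(C)(C)C(C)(C)O1)/C=C(\C)CCCO[Si](C)(C)C(C)(C)C | intermediate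
11 | (4S,5E)-9-[(tert-butyldimethylsilyl)oxy]-6-methylnon-5-en-1-yn-4-ol | C#CC[C@H](O)/C=C(\C)CCCO[Si](C)(C)C(C)(C)C | intermediate
12 | 2-(furan-3-yl)ethanol | OCCc1ccoc1 | starting material
13 | 3-(2-iodoethyl)furan | ICCc1ccoc1 | intermediate
14 | 2-(furan-3-yl)ethylzinc iodide | I[Zn]CCc1ccoc1 | intermediate
15 | {(1E,4S,5E)-9-[(tert-butyldimethylsilyl)oxy]-4-[(dimethylalumanyl)oxy]-2,6-dimethylnona-1,5-dien-1-yl}dimethylalumane | C[Al](C)/C=C(\C)C[C@H](O[Al](C)C)/C=C(\C)CCCO[Si](C)(C)C(C)(C)C | intermediate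
16 | {[(1E,4S,5E)-9-[(tert-butyldimethylsilyl)oxy]-1-iodo-2,6-dimethylnona-1,5-dien-4-yl]oxy}dimethylalumane | I/C=C(\C)C[C@H](O[Al](C)C)/C=C(\C)CCCO[Si](C)(C)C(C)(C)C | intermediate
17 | (4E,6S,8E)-1-[(tert-butyldimethylsilyl)oxy]-11-(furan-3-yl)-4,8-dimethylundeca-4,8-dien-6-ol | O[C@H](/C=C(\C)CCCO[Si](C)(C)C(C)(C)C)C/C(C)=C/CCc1ccoc1 | intermediate
18 | (4E,6S,8E)-1-[(tert-butyldimethylsilyl)oxy]-6-[(tert-butyldiphenylsilyl)oxy]-11-(furan-3-yl)-4,8-dimethylundeca-4,8-diene | CC(C)(C)[Si](c1ccccc1)(c1ccccc1)O[C@H](/C=C(\C)CCCO[Si](C)(C)C(C)(C)C)C/C(C)=C/CCc1ccoc1 | intermediate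
19 | (4E,6S,8E)-6-[(tert-butyldiphenylsilyl)oxy]-11-(furan-3-yl)-4,8-dimethylundeca-4,8-dien-1-ol | CC(C)(C)[Si](c1ccccc1)(c1ccccc1)O[C@H](/C=C(\C)CCCO)C/C(C)=C/CCc1ccoc1 | intermediate
20 | (4E,6S,8E)-6-[(tert-butyldiphenylsilyl)oxy]-11-(furan-3-yl)-4,8-dimethylundeca-4,8-dienal | CC(C)(C)[Si](c1ccccc1)(c1ccccc1)O[C@H](/C=C(\C)CCC=O)C/C(C)=C/CCc1ccoc1 | intermediate
21 | isopropenylmagnesium bromide | C=C(C)[Mg]Br | starting material
22 | (3RS,6E,8S,10E)-8-[(tert-butyldiphenylsilyl)oxy]-13-(furan-3-yl)-2,6,10-trimethyltrideca-1,6,10-trien-3-ol | CC(C)(C)[Si](c1ccccc1)(c1ccccc1)O[C@H](/C=C(\C)CCC(O)C(C)=C)C/C(C)=C/CCc1ccoc1 | intermediate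
23 | (1R,4E,6S,8E)-6-[(tert-butyldiphenylsilyl)oxy]-11-(furan-3-yl)-4,8-dimethyl-1-[(2S)-2-methyloxiran-2-yl]undeca-4,8-dien-1-ol | CC(C)(C)[Si](c1ccccc1)(c1ccccc1)O[C@H](/C=C(\C)CC[C@@H](O)[C@]1(C)CO1)C/C(C)=C/CCc1ccoc1 | intermediate
24 | diethyl malonate | CCOC(=O)CC(=O)OCC | starting material
25 | diethyl 2-[(2S,3R,6E,8S,10E)-8-[(tert-butyldiphenylsilyl)oxy]-13-(furan-3-yl)-2,3-dihydroxy-2,6,10-trimethyltrideca-6,10-dien-1-yl]propanedioate | CC(C)(C)[Si](c1ccccc1)(c1ccccc1)O[C@H](/C=C(\C)CC[C@@H](O)[C@@](C)(O)CC(C(=O)OCC)C(=O)OCC)C/C(C)=C/CCc1ccoc1 | intermediate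
26 | ethyl (3RS,5S)-5-[(1R,4E,6S,8E)-6-[(tert-butyldiphenylsilyl)oxy]-11-(furan-3-yl)-1-hydroxy-4,8-dimethylundeca-4,8-dien-1-yl]-5-methyl-2-oxooxolane-3-carboxylate | CC(C)(C)[Si](c1ccccc1)(c1ccccc1)O[C@H](/C=C(\C)CC[C@@H](O)[C@]1(C)CC(C(=O)OCC)C(=O)O1)C/C(C)=C/CCc1ccoc1 | intermediate
27 | (5S)-5-[(1R,4E,6S,8E)-6-[(tert-butyldiphenylsilyl)oxy]-11-(furan-3-yl)-1-hydroxy-4,8-dimethylundeca-4,8-dien-1-yl]-5-methyloxolan-2-one | CC(C)(C)[Si](c1ccccc1)(c1ccccc1)O[C@H](/C=C(\C)CC[C@@H](O)[C@]1(C)CCC(=O)O1)C/C(C)=C/CCc1ccoc1 | intermediate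
28 | (5S)-5-[(1R,4E,6S,8E)-11-(furan-3-yl)-1,6-dihydroxy-4,8-dimethylundeca-4,8-dien-1-yl]-5-methyloxolan-2-one | O[C@H](/C=C(\C)CC[C@@H](O)[C@]1(C)CCC(=O)O1)C/C(C)=C/CCc1ccoc1 | intermediate
29 | irciformonin F, (1R,4E,6S,8E)-11-(furan-3-yl)-4,8-dimethyl-1-[(2S)-2-methyl-5-oxooxolan-2-yl]undeca-4,8-diene-1,6-diyl diacetate | CC(=O)O[C@H](/C=C(\C)CC[C@@H](OC(C)=O)[C@]1(C)CCC(=O)O1)C/C(C)=C/CCc1ccoc1 | target

**Step count and risks**

Total step count: 16. Longest linear sequence: 14 steps (steps 1–4 and 7–16, from pent-4-yn-1-ol); the zinc reagent (steps 5–6) joins at step 7.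

Steps most likely to fail:

1. Step 7. The carbometalation of the alkoxide-bearing alkyne may stall, the alkenylalane may be protonated before iodination, or leftover methylaluminium species may transfer methyl to palladium in competition with the zinc reagent. The fallback sets out from 11 and 13 and comes back at 17. Carboalumination and iodination of 11 are run alone (Me3Al, Cp2ZrCl2, CH2Cl2; I2, THF) and worked up with aqueous potassium sodium tartrate to isolate (1E,4S,5E)-9-[(tert-butyldimethylsilyl)oxy]-1-iodo-2,6-dimethylnona-1,5-dien-4-ol F1. Iodide 13 is treated with t-BuLi (Et2O, −78 °C) and then B-methoxy-9-BBN to give lithium 9-[2-(furan-3-yl)ethyl]-9-methoxy-9-boranuidabicyclo[3.3.1]nonane F2. A B-alkyl Suzuki–Miyaura coupling of F1 with F2 (PdCl2(dppf), AsPh3, K3PO4, DMF/THF/H2O, rt) then gives 17.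

2. Step 12. The rate difference between the two C5 epimers may be too small on this long-chain substrate, the 2,2-disubstituted epoxy alcohol may be opened by isopropoxide at titanium, and half of the material is lost by design. The fallback sets out from 22 and comes back at 23. Dess–Martin oxidation of the epimer mixture gives (6E,8S,10E)-8-[(tert-butyldiphenylsilyl)oxy]-13-(furan-3-yl)-2,6,10-trimethyltrideca-1,6,10-trien-3-one F3. Corey–Bakshi–Shibata reduction with catecholborane and (S)-1-methyl-3,3-diphenyltetrahydro-1H,3H-pyrrolo[1,2-c][1,3,2]oxazaborole (cat., toluene, −78 °C), the isopropenyl group acting as the large substituent, should give (3R,6E,8S,10E)-8-[(tert-butyldiphenylsilyl)oxy]-13-(furan-3-yl)-2,6,10-trimethyltrideca-1,6,10-trien-3-ol F4. Hydroxyl-directed epoxidation with VO(acac)2 (cat.) and TBHP, erythro-selective for 2-substituted allylic alcohols through allylic 1,2-strain, then gives 23.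

3. Step 13. Attack at the neopentyl-type CH2 may be slow, base may shift the epoxide toward C5 (Payne-type migration), and ring closure through the C5 oxygen may give a six-membered lactone. The fallback sets out from 23 and comes back at 28.
   - Silylation (TESCl, imidazole, DMAP, CH2Cl2) gives (4E,6S,8E)-6-[(tert-butyldiphenylsilyl)oxy]-11-(furan-3-yl)-4,8-dimethyl-1-[(2S)-2-methyloxiran-2-yl]-1-[(triethylsilyl)oxy]undeca-4,8-diene with (1R) configuration F5.
   - Vinylmagnesium bromide with CuI (cat., THF, −30 °C) opens the epoxide at CH2 to give (4S,5R,8E,10S,12E)-10-[(tert-butyldiphenylsilyl)oxy]-15-(furan-3-yl)-4,8,12-trimethyl-5-[(triethylsilyl)oxy]pentadeca-1,8,12-trien-4-ol F6.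
   - Hydroboration of the terminal vinyl group with 9-BBN and oxidation with NaBO3·4H2O gives (4S,5R,8E,10S,12E)-10-[(tert-butyldiphenylsilyl)oxy]-15-(furan-3-yl)-4,8,12-trimethyl-5-[(triethylsilyl)oxy]pentadeca-8,12-diene-1,4-diol F7.
   - Oxidative lactonization of the 1,4-diol with 2,2,6,6-tetramethylpiperidin-1-oxyl (cat.) and PhI(OAc)2 gives (5S)-5-[(1R,4E,6S,8E)-6-[(tert-butyldiphenylsilyl)oxy]-11-(furan-3-yl)-4,8-dimethyl-1-[(triethylsilyl)oxy]undeca-4,8-dien-1-yl]-5-methyloxolan-2-one F8.
   - TBAF/AcOH removes both silyl groups to give 28.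

**Further compounds**

F1 | step 7 | (1E,4S,5E)-9-[(tert-butyldimethylsilyl)oxy]-1-iodo-2,6-dimethylnona-1,5-dien-4-ol | I/C=C(\C)C[C@H](O)/C=C(\C)CCCO[Si](C)(C)C(C)(C)C
F2 | step 7 | lithium 9-[2-(furan-3-yl)ethyl]-9-methoxy-9-boranuidabicyclo[3.3.1]nonane | [Li+].CO[B-]1(CCc2ccoc2)C2CCCC1CCC2
F3 | step 12 | (6E,8S,10E)-8-[(tert-butyldiphenylsilyl)oxy]-13-(furan-3-yl)-2,6,10-trimethyltrideca-1,6,10-trien-3-one | CC(C)(C)[Si](c1ccccc1)(c1ccccc1)O[C@H](/C=C(\C)CCC(=O)C(C)=C)C/C(C)=C/CCc1ccoc1
F4 | step 12 | (3R,6E,8S,10E)-8-[(tert-butyldiphenylsilyl)oxy]-13-(furan-3-yl)-2,6,10-trimethyltrideca-1,6,10-trien-3-ol | CC(C)(C)[Si](c1ccccc1)(c1ccccc1)O[C@H](/C=C(\C)CC[C@@H](O)C(C)=C)C/C(C)=C/CCc1ccoc1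
F5 | step 13 | (1R,4E,6S,8E)-6-[(tert-butyldiphenylsilyl)oxy]-11-(furan-3-yl)-4,8-dimethyl-1-[(2S)-2-methyloxiran-2-yl]-1-[(triethylsilyl)oxy]undeca-4,8-diene | CC(C)(C)[Si](c1ccccc1)(c1ccccc1)O[C@H](/C=C(\C)CC[C@@H](O[Si](CC)(CC)CC)[C@]1(C)CO1)C/C(C)=C/CCc1ccoc1
F6 | step 13 | (4S,5R,8E,10S,12E)-10-[(tert-butyldiphenylsilyl)oxy]-15-(furan-3-yl)-4,8,12-trimethyl-5-[(triethylsilyl)oxy]pentadeca-1,8,12-trien-4-ol | CC(C)(C)[Si](c1ccccc1)(c1ccccc1)O[C@H](/C=C(\C)CC[C@@H](O[Si](CC)(CC)CC)[C@@](C)(O)CC=C)C/C(C)=C/CCc1ccoc1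
F7 | step 13 | (4S,5R,8E,10S,12E)-10-[(tert-butyldiphenylsilyl)oxy]-15-(furan-3-yl)-4,8,12-trimethyl-5-[(triethylsilyl)oxy]pentadeca-8,12-diene-1,4-diol | CC(C)(C)[Si](c1ccccc1)(c1ccccc1)O[C@H](/C=C(\C)CC[C@@H](O[Si](CC)(CC)CC)[C@@](C)(O)CCCO)C/C(C)=C/CCc1ccoc1
F8 | step 13 | (5S)-5-[(1R,4E,6S,8E)-6-[(tert-butyldiphenylsilyl)oxy]-11-(furan-3-yl)-4,8-dimethyl-1-[(triethylsilyl)oxy]undeca-4,8-dien-1-yl]-5-methyloxolan-2-one | CC(C)(C)[Si](c1ccccc1)(c1ccccc1)O[C@H](/C=C(\C)CC[C@@H](O[Si](CC)(CC)CC)[C@]1(C)CCC(=O)O1)C/C(C)=C/CCc1ccoc1
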